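## Retrosynthetic overview

1. Feature: the benzo ring of the benzofuran (C3a', C4', C5', C6', C7', C7a') carries C5'–CH3 between C4'–OCH3 and C6'–OH. These two oxygens are nearly equivalent, so they must arrive already differentiated.
2. Endgame: the target is traced back to the 7-O-benzyl, 6'-O-TIPS, 4'-OH benzofuran by O-methylation, desilylation and debenzylation.
3. Key disconnection: the benzo ring is traced back to a 5-(flavan-8-yl)-2-furyl diazomethyl ketone and 1-(triisopropylsilyloxy)propyne. The cascade is photo-Wolff, [2+2], 4π opening and 6π closure, forming C7a'–C7', C6'–C7', C4'–C5' and C3a'–C4'.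
4. The diazoketone comes from a furoic ester, made by Suzuki coupling at C8 of a (2S)-8-bromoflavan. That bromide comes from (2S)-alpinetin, the source of C2, by O-benzylation, C4 deoxygenation and C8 bromination. The siloxyalkyne comes from ethyl acetate through an ynolate.
5. Ring order: rings A, B and C come with alpinetin, the furan is bought, and the benzo ring is grown last on the furan.

Key step: step 9

Assumption: commercial alpinetin is taken as the natural (2S)-(−) enantiomer, and its enantiopurity is verified by chiral HPLC before step 1.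

Locants: flavan atoms are unprimed (ring A benzo, ring B 2-phenyl, ring C pyran) and benzofuran atoms are primed.

## Route

Step 1
Reactants: 1 (2S)-alpinetin
Product: 2 (2S)-7-benzyloxy-5-methoxyflavanone
Conditions: BnOH, PPh3, DIAD, THF, 0 °C → rt
Reagents that add atoms: benzyl alcohol, OCc1ccccc1
Why: Mitsunobu etherification of the acidic 7-OH (para to the C4 carbonyl) needs no added base, so the retro-oxa-Michael opening of ring C to the chalcone, by which flavanones racemise at C2, is not triggered.

Step 2
Reactants: 2 (2S)-7-benzyloxy-5-methoxyflavanone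
Product: 3 (2S,4S)-7-benzyloxy-5-methoxyflavan-4-ol (2,4-cis)
Conditions: NaBH4, THF/MeOH, −10 → 0 °C
Reagents that add atoms: none
Why: Borohydride 1,2-reduction at low temperature should outpace enolisation, and axial hydride delivery to the half-chair with equatorial 2-phenyl sets the 2,4-cis (4S) carbinol, a centre that is erased in step 3.

Step 3
Reactants: 3 (2S,4S)-7-benzyloxy-5-methoxyflavan-4-ol
Product: 4 (2S)-7-benzyloxy-5-methoxyflavan
Conditions: Et3SiH (5 equiv), CH2Cl2, −30 °C, then CF3CO2H dropwise, → 0 °C
Reagents that add atoms: none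
Why: In this ionic hydrogenation (Kursanov–Parnes reduction) acid ionises the C4 carbinol to a cation stabilised by O1, 5-OMe and 7-OBn, the excess silane already present should capture it before it alkylates another ring A or loses H3, and C2 with its unactivated phenyl group is not ionised.

Step 4
Reactants: 4 (2S)-7-benzyloxy-5-methoxyflavan
Product: 5 (2S)-7-benzyloxy-8-bromo-5-methoxyflavan
Conditions: NBS (1.0 equiv), CH2Cl2, −78 → 0 °C, dark
Reagents that add atoms: N-bromosuccinimide, O=C1CCC(=O)N1Br
Why: Electrophilic aromatic bromination of 5,7-di-O-alkylflavans (per-O-benzylcatechin is the model) goes to C8, which lies between the tied-back O1 and 7-OBn and para to 5-OMe, whereas C6 is shielded by two freely rotating alkoxy groups; the site is to be confirmed by NOE from the remaining H6 to both OCH3 and OCH2Ph.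

Step 5
Reactants: 5 (2S)-7-benzyloxy-8-bromo-5-methoxyflavan; 6 [5-(methoxycarbonyl)furan-2-yl]boronic acid
Product: 7 methyl 5-[(2S)-7-benzyloxy-5-methoxyflavan-8-yl]furan-2-carboxylate
Conditions: Pd(OAc)2 (5 mol %), SPhos (10 mol %), K3PO4, THF/H2O, 45 °C, 6 (2 equiv) in portions
Reagents that add atoms: none
Why: In this Suzuki–Miyaura coupling the bulky, electron-rich biarylphosphine lets zerovalent palladium insert into the electron-rich, doubly ortho-substituted C8–Br bond at mild temperature, and portionwise excess boronic acid compensates for protodeboronation.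

Step 6
Reactants: 7 methyl 5-[(2S)-7-benzyloxy-5-methoxyflavan-8-yl]furan-2-carboxylate
Product: 8 5-[(2S)-7-benzyloxy-5-methoxyflavan-8-yl]furan-2-carboxylic acid
Conditions: LiOH·H2O, THF/MeOH/H2O, rt; then 1 M HCl to pH 3
Reagents that add atoms: lithium hydroxide, [Li+].[OH-]
Why: Saponification of the unhindered furoate is routine, and the ethers and C2 are inert to hydroxide now that the C4 carbonyl is gone.

Step 7
Reactants: 8 5-[(2S)-7-benzyloxy-5-methoxyflavan-8-yl]furan-2-carboxylic acid
Product: 10 2-diazo-1-{5-[(2S)-7-benzyloxy-5-methoxyflavan-8-yl]furan-2-yl}ethanone, via acid chloride 9 (not isolated)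
Conditions: Me2C=C(Cl)NMe2, CH2Cl2, 0 °C → rt; then added to CH2N2 (4 equiv), Et2O, 0 °C
Reagents that add atoms: diazomethane, C=[N+]=[N-]; 1-chloro-N,N,2-trimethylprop-1-en-1-amine, CC(C)=C(Cl)N(C)C (supplies the chlorine of 9)
Why: This is the diazomethane acylation of the Arndt–Eistert sequence; the Ghosez reagent forms the acid chloride under neutral conditions, so no HCl, oxalyl or Vilsmeier electrophile meets the nucleophilic C6 of ring A, and excess CH2N2 takes up HCl so that no chloromethyl ketone forms.

Step 8
Reactants: 11 ethyl acetate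
Product: 14 1-(triisopropylsilyloxy)prop-1-yne, via dibromoenolate 12 (not isolated), via lithium propynolate 13 (not isolated)
Conditions: CH2Br2, LiTMP (lithium 2,2,6,6-tetramethylpiperidide), THF, −78 °C; LiN(SiMe3)2, −78 → −20 °C; n-BuLi, −78 °C → rt; i-Pr3SiCl, −78 °C → rt
Reagents that add atoms: dibromomethane, BrCBr (one carbon); chlorotriisopropylsilane, CC(C)[Si](Cl)(C(C)C)C(C)C
Why: In this Kowalski ynolate synthesis LiCHBr2 acylates on the ester, enolate 12 undergoes Br–Li exchange and a carbenoid 1,2-shift of methyl to give ynolate 13, and the bulky silyl chloride reacts at oxygen rather than at carbon.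

Step 9
Reactants: 10 2-diazo-1-{5-[(2S)-7-benzyloxy-5-methoxyflavan-8-yl]furan-2-yl}ethanone; 14 1-(triisopropylsilyloxy)prop-1-yne
Product: 19 (2S)-7-benzyloxy-8-[4-hydroxy-5-methyl-6-(triisopropylsilyloxy)benzofuran-2-yl]-5-methoxyflavan, via furylketene 15 (not isolated), via cyclobutenone 16 (not isolated), via dienylketene 17 (not isolated), via dienone tautomer 18 (not isolated)
Conditions: 14 (2 equiv), ClCH2CH2Cl (degassed, Ar), hν 365 nm (LED; or medium-pressure Hg lamp through Pyrex), rt; then 80 °C in the dark
Reagents that add atoms: none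
Why: Long-wave excitation of the 5-aryl-2-furoyl diazoketone chromophore of 10 expels N2 with a 1,2-shift of furan C2 from the carbonyl carbon to the diazo carbon (photo-Wolff, C7a'–C7'), and the carbonyl carbon of furylketene 15 is attacked by the nucleophilic, methyl-bearing carbon of ynol ether 14 in a regiospecific [2+2] cycloaddition (C4'–C5' and C6'–C7') to give cyclobutenone 16. At 80 °C ring strain drives reversible conrotatory 4π opening of 16 across the old ketene C=C bond, the isomer 17 with furyl cis to the ketene unit closes irreversibly by disrotatory 6π electrocyclisation of the ketene carbon onto furan C3 (C3a'–C4'), and dienone 18 enolises to phenol 19. The closest known reaction type is the second-generation Danheiser benzannulation of aryl and heteroaryl α-diazo ketones with siloxyalkynes. The only lasting ring, the six-membered benzo ring C3a'–C4'–C5'–C6'–C7'–C7a', is closed by the 6π electrocyclisation, and the four-membered ring of 16 is transient. No lasting stereocentre is made (C4 of 16 and C3a' of 18 vanish on opening and enolisation), and the remote C2 belongs to no chromophore excited at 365 nm, so it should stay (S). The step needs regiocontrol and selective excitation: the oxygen-polarised alkyne fixes CH3 at C5' and OTIPS at C6', furan C3 is the only carbon within reach of the ketene, and 365 nm light should spare the benzyl aryl ether, the C2–O1 bond, 16 and 19, so that all ketene is consumed before any acylable phenol appears.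

Step 10
Reactants: 19 (2S)-7-benzyloxy-8-[4-hydroxy-5-methyl-6-(triisopropylsilyloxy)benzofuran-2-yl]-5-methoxyflavan
Product: 20 (2S)-7-benzyloxy-5-methoxy-8-[4-methoxy-5-methyl-6-(triisopropylsilyloxy)benzofuran-2-yl]flavan
Conditions: CH3I, K2CO3 (anhydrous), acetone, 45 °C
Reagents that add atoms: iodomethane, CI
Why: Williamson O-methylation can reach only the single free hydroxyl at C4', and the bulky aryl TIPS ether at C6' should withstand anhydrous carbonate in acetone.

Step 11
Reactants: 20 (2S)-7-benzyloxy-5-methoxy-8-[4-methoxy-5-methyl-6-(triisopropylsilyloxy)benzofuran-2-yl]flavan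
Product: 21 (2S)-7-benzyloxy-8-(6-hydroxy-4-methoxy-5-methylbenzofuran-2-yl)-5-methoxyflavan
Conditions: Bu4NF, AcOH, THF, 0 °C → rt
Reagents that add atoms: none
Why: Fluoride-driven cleavage of the Si–O bond is selective for the silyl ether, and the acetic acid buffer protonates the electron-rich phenoxide at once and so limits its air oxidation.

Step 12
Reactants: 21 (2S)-7-benzyloxy-8-(6-hydroxy-4-methoxy-5-methylbenzofuran-2-yl)-5-methoxyflavan
Product: 22 (2S)-8-(6-hydroxy-4-methoxy-5-methylbenzofuran-2-yl)-5-methoxyflavan-7-ol (target)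
Conditions: H2 (1 atm), 10% Pd/C, EtOAc/EtOH, rt, stopped after one equivalent of H2
Reagents that add atoms: none
Why: In this catalytic hydrogenolysis the primary O–CH2Ph bond is cleaved faster than the secondary, ring-held C2–O1 benzylic bond, as is routine for O-benzylated flavans, and the hindered aromatic C2'=C3' bond of a 2-arylbenzofuran should not be saturated at 1 atm in a neutral solvent, so C2 stays (S).

## Compound list

1 | (2S)-alpinetin, (2S)-7-hydroxy-5-methoxyflavanone | COc1cc(O)cc2c1C(=O)C[C@@H](c1ccccc1)O2 | starting material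
2 | (2S)-7-benzyloxy-5-methoxyflavanone | COc1cc(OCc3ccccc3)cc2c1C(=O)C[C@@H](c1ccccc1)O2 | intermediate
3 | (2S,4S)-7-benzyloxy-5-methoxyflavan-4-ol (2,4-cis) | COc1cc(OCc3ccccc3)cc2c1[C@@H](O)C[C@@H](c1ccccc1)O2 | intermediate
4 | (2S)-7-benzyloxy-5-methoxyflavan | COc1cc(OCc3ccccc3)cc2c1CC[C@@H](c1ccccc1)O2 | intermediate
5 | (2S)-7-benzyloxy-8-bromo-5-methoxyflavan | COc1cc(OCc3ccccc3)c(Br)c2c1CC[C@@H](c1ccccc1)O2 | intermediate
6 | [5-(methoxycarbonyl)furan-2-yl]boronic acid | COC(=O)c1ccc(B(O)O)o1 | starting material
7 | methyl 5-[(2S)-7-benzyloxy-5-methoxyflavan-8-yl]furan-2-carboxylate | COc1cc(OCc5ccccc5)c(-c3ccc(C(=O)OC)o3)c2c1CC[C@@H](c1ccccc1)O2 | intermediate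
8 | 5-[(2S)-7-benzyloxy-5-methoxyflavan-8-yl]furan-2-carboxylic acid | COc1cc(OCc5ccccc5)c(-c3ccc(C(=O)O)o3)c2c1CC[C@@H](c1ccccc1)O2 | intermediate
9 | 5-[(2S)-7-benzyloxy-5-methoxyflavan-8-yl]furan-2-carbonyl chloride | COc1cc(OCc5ccccc5)c(-c3ccc(C(=O)Cl)o3)c2c1CC[C@@H](c1ccccc1)O2 | intermediate
10 | 2-diazo-1-{5-[(2S)-7-benzyloxy-5-methoxyflavan-8-yl]furan-2-yl}ethanone | COc1cc(OCc5ccccc5)c(-c3ccc(C(=O)C=[N+]=[N-])o3)c2c1CC[C@@H](c1ccccc1)O2 | intermediate
11 | ethyl acetate | CCOC(C)=O | starting material
12 | lithium 1,1-dibromoprop-1-en-2-olate | CC([O-])=C(Br)Br.[Li+] | intermediate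
13 | lithium prop-1-yn-1-olate | CC#C[O-].[Li+] | intermediate
14 | 1-(triisopropylsilyloxy)prop-1-yne | CC#CO[Si](C(C)C)(C(C)C)C(C)C | intermediate
15 | {5-[(2S)-7-benzyloxy-5-methoxyflavan-8-yl]furan-2-yl}ketene | COc1cc(OCc5ccccc5)c(-c3ccc(C=C=O)o3)c2c1CC[C@@H](c1ccccc1)O2 | intermediate
16 | 4-{5-[(2S)-7-benzyloxy-5-methoxyflavan-8-yl]furan-2-yl}-2-methyl-3-(triisopropylsilyloxy)cyclobut-2-en-1-one (both epimers at ring C4) | COc1cc(OCc5ccccc5)c(-c3ccc(C4C(=O)C(C)=C4O[Si](C(C)C)(C(C)C)C(C)C)o3)c2c1CC[C@@H](c1ccccc1)O2 | intermediate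
17 | 4-{5-[(2S)-7-benzyloxy-5-methoxyflavan-8-yl]furan-2-yl}-2-methyl-3-(triisopropylsilyloxy)buta-1,3-dien-1-one, furyl cis to the ketene-bearing carbon | C(/c1ccc(o1)-c1c(OCc2ccccc2)cc(OC)c2CC[C@@H](c3ccccc3)Oc12)=C(O[Si](C(C)C)(C(C)C)C(C)C)/C(C)=C=O | intermediate
18 | 3a'H-benzofuran-4'-one (keto tautomer of 19, both epimers at C3a') | COc1cc(OCc5ccccc5)c(C3=CC4C(=O)C(C)=C(O[Si](C(C)C)(C(C)C)C(C)C)C=C4O3)c2c1CC[C@@H](c1ccccc1)O2 | intermediate
19 | (2S)-7-benzyloxy-8-[4-hydroxy-5-methyl-6-(triisopropylsilyloxy)benzofuran-2-yl]-5-methoxyflavan | COc1cc(OCc5ccccc5)c(-c3cc4c(O)c(C)c(O[Si](C(C)C)(C(C)C)C(C)C)cc4o3)c2c1CC[C@@H](c1ccccc1)O2 | intermediate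
20 | (2S)-7-benzyloxy-5-methoxy-8-[4-methoxy-5-methyl-6-(triisopropylsilyloxy)benzofuran-2-yl]flavan | COc1cc(OCc5ccccc5)c(-c3cc4c(OC)c(C)c(O[Si](C(C)C)(C(C)C)C(C)C)cc4o3)c2c1CC[C@@H](c1ccccc1)O2 | intermediate
21 | (2S)-7-benzyloxy-8-(6-hydroxy-4-methoxy-5-methylbenzofuran-2-yl)-5-methoxyflavan | COc1cc(OCc5ccccc5)c(-c3cc4c(OC)c(C)c(O)cc4o3)c2c1CC[C@@H](c1ccccc1)O2 | intermediate
22 | (2S)-8-(6-hydroxy-4-methoxy-5-methylbenzofuran-2-yl)-5-methoxyflavan-7-ol | COc1cc(O)c(-c2cc3c(OC)c(C)c(O)cc3o2)c2c1CC[C@@H](c1ccccc1)O2 | target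

## Step count and risks

Total step count: 12. Longest linear sequence: 11 (steps 1–7 and 9–12). Step 8 is a one-step side branch.

**1. Step 9.** Three things may go wrong:
- The photolysis may be slowed by competing light absorption of the arylfuran unit and of accumulating products.
- The furan may be photo-oxidised by traces of oxygen.
- The ketene may dimerise faster than it is trapped.

The fallback makes the ketene in the dark by dehydrochlorination instead of by light. Setting out from 10, a silver-catalysed Wolff rearrangement in aqueous THF (AgO2CPh, Et3N, rt) should give 2-{5-[(2S)-7-benzyloxy-5-methoxyflavan-8-yl]furan-2-yl}acetic acid F1. Me2C=C(Cl)NMe2 in CH2Cl2 converts it into the furylacetyl chloride F2. Slow addition of Et3N to F2 and 14 in toluene at rt releases furylketene 15, which is trapped as 16. Heating to 110 °C carries 16 through 17 and 18, and the sequence rejoins the route at 19.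

**2. Step 5.** Protodeboronation of the 2-furylboronic acid may outrun oxidative addition and transmetalation at the crowded, electron-rich C8. The fallback inverts the polarity and uses a Negishi coupling. Setting out from 5, Br–Li exchange (n-BuLi, THF, −78 °C) gives the 8-lithioflavan F3, and ZnCl2 converts it into the flavan-8-ylzinc chloride F4. Coupling with commercial methyl 5-bromofuran-2-carboxylate (COC(=O)c1ccc(Br)o1), an activated electrophile, under Pd2(dba)3/SPhos in THF at rt to 50 °C should give 7, where the route is rejoined.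

**3. Step 3.** The C4 cation may alkylate ring A of a second molecule, which leads to oligomerisation. It may also lose H3 and then disproportionate by hydride transfer through a flavylium ion, a process that would erode the enantiopurity at C2. The fallback uses elimination under base followed by concerted hydrogen transfer, with no acid. Setting out from 3, MsCl/Et3N in CH2Cl2 at 0 °C should give (2S)-7-benzyloxy-5-methoxyflav-3-ene F5. Diimide (2-nitrobenzenesulfonohydrazide, Et3N, CH2Cl2, rt, dark) then saturates C3=C4 without touching the benzyl ether or C2–O1, and the route is rejoined at 4.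

Further compounds
F1 | step 9 | 2-{5-[(2S)-7-benzyloxy-5-methoxyflavan-8-yl]furan-2-yl}acetic acid | COc1cc(OCc5ccccc5)c(-c3ccc(CC(=O)O)o3)c2c1CC[C@@H](c1ccccc1)O2
F2 | step 9 | 2-{5-[(2S)-7-benzyloxy-5-methoxyflavan-8-yl]furan-2-yl}acetyl chloride | COc1cc(OCc5ccccc5)c(-c3ccc(CC(=O)Cl)o3)c2c1CC[C@@H](c1ccccc1)O2
F3 | step 5 | [(2S)-7-benzyloxy-5-methoxyflavan-8-yl]lithium | COc1cc(OCc3ccccc3)c([Li])c2c1CC[C@@H](c1ccccc1)O2
F4 | step 5 | [(2S)-7-benzyloxy-5-methoxyflavan-8-yl]zinc chloride | COc1cc(OCc3ccccc3)c([Zn]Cl)c2c1CC[C@@H](c1ccccc1)O2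
F5 | step 3 | (2S)-7-benzyloxy-5-methoxyflav-3-ene | COc1cc(OCc3ccccc3)cc2c1C=C[C@@H](c1ccccc1)O2
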